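**Plan**

- Cuts (retro): the five O‑benzyl groups and a C‑6′ bromine; the spiro C–C(=O) bond together with C‑8′–H (hydroacylation of a furan C=C); the diaryl ether O–C(aryl) bond; the furan O‑7′–C‑8′ bond; the chroman C‑4–C‑4a bond, traced back to the C‑3–C‑3a bond of a 3‑(iodomethyl)‑2‑aryl‑2,3‑dihydrobenzofuran; the exocyclic C–C and the O‑1–C‑2 ether bond of that ring; the aryl ketone bond to phloroglucinol.
- Forward: phloroglucinol is acylated first, so the later C‑8 substituent is fixed by symmetry → aryl 1‑arylallyl ether → five‑membered dihydrobenzofuran → six‑membered chroman by ring expansion → furanone ring → diaryl ether → spiro benzofuranone ring → deprotection.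
- Enabling feature: the chroman CH2‑4 is bonded to aromatic C‑4a, which lies between two oxygen‑bearing carbons (C‑5, C‑8a). In a dihydrobenzofuran that shares O‑1 and C‑2 and carries an exocyclic CH2 radical on C‑3, this electron‑rich aryl carbon is β to the radical and shifts 1,2 (neophyl), so the CH2 enters the ring.
- Stereochemistry: flavan C‑2 comes from Ir/phosphoramidite allylic etherification and is untouched by the ring expansion, in which both C‑3 epimers of the precursor converge. The spiro centre and C‑8′ are set together by a syn hydroacylation under chiral carbene control.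
- Helpers: the CH2I radical handle, a bromine that blocks C‑6 (removed in the last step), benzyl ethers.

Key step: step 10

Remark: the absolute sense of induction in steps 6 and 14 is assigned by analogy; in each case the catalyst enantiomer is the one that gives the configuration written.

**Step 1**
Reactants: 1 phloroglucinol; 2 2-[4-(benzyloxy)phenyl]acetonitrile
Product: 4 2-[4-(benzyloxy)phenyl]-1-(2,4,6-trihydroxyphenyl)ethan-1-one, via 2-[4-(benzyloxy)phenyl]-1-(2,4,6-trihydroxyphenyl)ethan-1-iminium chloride 3 (not isolated)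
Conditions: ZnCl2, HCl (g), Et2O, 0 °C; then H2O, 100 °C
Reagents that add atoms: water, O
Why: Hoesch acylation of the symmetric, very electron-rich arene stops after one acylation because the ketiminium salt is deactivated, and its hydrolysis gives the ketone; the aryl benzyl ether should tolerate HCl/ZnCl2 at 0 °C.

**Step 2**
Reactants: 4 2-[4-(benzyloxy)phenyl]-1-(2,4,6-trihydroxyphenyl)ethan-1-one
Product: 5 1-[4-(benzyloxy)-2,6-dihydroxyphenyl]-2-[4-(benzyloxy)phenyl]ethan-1-one
Conditions: BnBr (1.0 equiv), K2CO3 (1.1 equiv), DMF, 0 °C → rt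
Reagents that add atoms: benzyl bromide, BrCc1ccccc1
Why: Williamson etherification should take the 4-OH, the most acidic and only non-chelated hydroxyl (para to the acyl group), while the two ortho hydroxyls are held by the carbonyl.

**Step 3**
Reactants: 6 4-(benzyloxy)benzaldehyde
Product: 7 ethyl (2E)-3-[4-(benzyloxy)phenyl]prop-2-enoate
Conditions: (EtO)2P(O)CH2CO2Et, NaH, THF, 0 °C → rt
Reagents that add atoms: triethyl phosphonoacetate, CCOC(=O)CP(=O)(OCC)OCC
Why: Horner–Wadsworth–Emmons olefination with a stabilised phosphonate is E-selective.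

**Step 4**
Reactants: 7 ethyl (2E)-3-[4-(benzyloxy)phenyl]prop-2-enoate
Product: 8 (2E)-3-[4-(benzyloxy)phenyl]prop-2-en-1-ol
Conditions: DIBAL-H (2.2 equiv), CH2Cl2, −78 °C; Rochelle salt work-up
Reagents that add atoms: none
Why: DIBAL-H reduces the conjugated ester 1,2 to the allylic alcohol without touching the alkene.

**Step 5**
Reactants: 8 (2E)-3-[4-(benzyloxy)phenyl]prop-2-en-1-ol
Product: 9 (2E)-3-[4-(benzyloxy)phenyl]prop-2-en-1-yl methyl carbonate
Conditions: ClCO2Me, pyridine, CH2Cl2, 0 °C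
Reagents that add atoms: methyl chloroformate, COC(=O)Cl
Why: Acylation of the primary alcohol gives the linear allylic carbonate needed as leaving group for iridium.

**Step 6**
Reactants: 5 1-[4-(benzyloxy)-2,6-dihydroxyphenyl]-2-[4-(benzyloxy)phenyl]ethan-1-one; 9 (2E)-3-[4-(benzyloxy)phenyl]prop-2-en-1-yl methyl carbonate
Product: 10 1-[4-(benzyloxy)-2-{[(1S)-1-[4-(benzyloxy)phenyl]prop-2-en-1-yl]oxy}-6-hydroxyphenyl]-2-[4-(benzyloxy)phenyl]ethan-1-one
Conditions: 5, LiHMDS (1.0 equiv), THF, 0 °C; then 9, [Ir(cod)Cl]2 (2 mol %), (Sa)-binaphthyl-2,2′-diyl N,N-bis[(S)-1-phenylethyl]phosphoramidite (4 mol %, pre-activated with n-PrNH2), THF, 40 °C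
Reagents that add atoms: none
Why: Iridium/phosphoramidite-catalysed asymmetric allylic etherification: the phenoxide of one of the two equivalent ortho hydroxyls attacks the substituted terminus of the allyl–Ir intermediate, and the cyclometallated chiral ligand fixes the face, which sets the S ether carbon (the later flavan C-2).

**Step 7**
Reactants: 10 (allyl ether of step 6)
Product: 12 1-[4-(benzyloxy)-3-bromo-2-hydroxy-5-iodo-6-{[(1S)-1-[4-(benzyloxy)phenyl]prop-2-en-1-yl]oxy}phenyl]-2-[4-(benzyloxy)phenyl]ethan-1-one, via 1-[4-(benzyloxy)-3-bromo-2-hydroxy-6-{[(1S)-1-[4-(benzyloxy)phenyl]prop-2-en-1-yl]oxy}phenyl]-2-[4-(benzyloxy)phenyl]ethan-1-one 11 (not isolated)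
Conditions: NBS (1.0 equiv), MeCN, −20 °C; then NIS (1.1 equiv), 0 °C → rt
Reagents that add atoms: N-bromosuccinimide, O=C1CCC(=O)N1Br; N-iodosuccinimide, O=C1CCC(=O)N1I
Why: Electrophilic aromatic halogenation: bromine should enter ortho to the free hydrogen-bonded hydroxyl (C-3, a blocking group), iodine then takes the only remaining ring CH (C-5, ortho to the allyl ether oxygen), and the acid-free conditions spare the ionisable 1-arylallyl ether and the vinyl group.

**Step 8**
Reactants: 12 (bromo-iodo allyl ether of step 7)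
Product: 14 1-[(2S,3RS)-4-(benzyloxy)-2-[4-(benzyloxy)phenyl]-5-bromo-6-hydroxy-3-(hydroxymethyl)-2,3-dihydro-1-benzofuran-7-yl]-2-[4-(benzyloxy)phenyl]ethan-1-one, via the corresponding 3-(hydroperoxymethyl) compound 13 (not isolated)
Conditions: Bu3SnH (2.5 equiv, slow addition), stream of dry air, toluene, 60 °C; then PPh3
Reagents that add atoms: dioxygen, O=O
Why: Oxygenative aryl-radical cyclisation: the stannyl radical takes iodine in preference to bromine, the aryl radical closes 5-exo-trig onto the vinyl group faster than it is trapped, the primary radical is caught by O2 and the hydroperoxide is reduced by PPh3; C-2 is untouched and the C-3 epimers are both carried on.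

**Step 9**
Reactants: 14 (3-hydroxymethyl dihydrobenzofuran of step 8)
Product: 15 1-[(2S,3RS)-4-(benzyloxy)-2-[4-(benzyloxy)phenyl]-5-bromo-6-hydroxy-3-(iodomethyl)-2,3-dihydro-1-benzofuran-7-yl]-2-[4-(benzyloxy)phenyl]ethan-1-one
Conditions: PPh3, imidazole, I2 (added last), CH2Cl2, 0 °C → rt
Reagents that add atoms: iodine, II
Why: Appel iodination converts the primary alcohol into the iodide with the phenol and ketone left alone.

**Step 10**
Reactants: 15 (3-iodomethyl dihydrobenzofuran of step 9)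
Product: 17 1-[(2S)-5-(benzyloxy)-2-[4-(benzyloxy)phenyl]-6-bromo-7-hydroxy-3,4-dihydro-2H-chromen-8-yl]-2-[4-(benzyloxy)phenyl]ethan-1-one, via 1-[(2R,3RS)-5-(benzyloxy)-2-[4-(benzyloxy)phenyl]-6-bromo-7-hydroxy-3-iodo-3,4-dihydro-2H-chromen-8-yl]-2-[4-(benzyloxy)phenyl]ethan-1-one 16 (not isolated)
Conditions: (Bu3Sn)2 (0.2 equiv), hν (sun lamp), degassed PhH (0.05 M), 80 °C; then Bu3SnH (1.2 equiv), AIBN, 80 °C
Reagents that add atoms: none
Why: Stannyl radicals from the photolysed ditin abstract the primary iodine of 15; the CH2 radical adds to the ipso carbon C-3a of the fused arene (3-exo-trig) to give a spiro-cyclopropane cyclohexadienyl radical, stabilised by the oxygens on both ortho carbons and the para carbon, which reopens at the former C-3–C-3a bond so that the CH2 is inserted between C-3 and the arene and the five-membered ring O-1/C-2/C-3/C-3a/C-7a becomes the six-membered chroman ring of a secondary chroman-3-yl radical (neophyl 1,2-aryl shift, the net result of a 6-endo closure). The closest known reaction type is the neophyl ring expansion of (2,3-dihydrobenzofuran-3-yl)methyl radicals to chroman-3-yl radicals that accompanies aryl-radical cyclisations at low stannane concentration. As no hydrogen donor is present in the first stage, the slow shift cannot be outrun by reduction; the rearranged radical takes iodine from 15 in a chain and the six-ring secondary iodide 16 should accumulate as the thermodynamic sink, after which Bu3SnH removes the iodine. No new stereocentre remains in 17: C-3 of 16 forms without control and ends as CH2, both C-3 epimers of 15 converge, and C-2, which takes part in no bond change, keeps the configuration set in step 6 (the descriptor R in 16 is only a priority change). The step needs abstraction of the alkyl iodine in preference to the aryl bromine (much faster for stannyl radicals), migration of the arene (the only π system on C-3), and survival of the C-2–O-1 bond in the β-aryloxy radical, for which the short radical lifetime under iodine transfer and the fast reduction in the second stage are relied on.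

**Step 11**
Reactants: 17 (8-arylacetyl-7-hydroxyflavan of step 10)
Product: 19 (2S,8RS)-5-(benzyloxy)-2,8-bis[4-(benzyloxy)phenyl]-6-bromo-2,3,4,8-tetrahydro-9H-furo[2,3-h]chromen-9-one, via the α-iodo ketone 1-[(2S)-5-(benzyloxy)-2-[4-(benzyloxy)phenyl]-6-bromo-7-hydroxy-3,4-dihydro-2H-chromen-8-yl]-2-[4-(benzyloxy)phenyl]-2-iodoethan-1-one 18 (not isolated)
Conditions: LiHMDS (2.1 equiv), THF, −78 °C; I2 (1.0 equiv), −78 °C → rt
Reagents that add atoms: none
Why: Double deprotonation gives the phenoxide/enolate, the enolate carbon is iodinated and the neighbouring phenoxide displaces iodide (5-exo-tet Williamson closure) to form the 2-arylbenzofuran-3(2H)-one; the fully substituted A ring cannot be halogenated, and the new C-8 centre is enolisable and is erased in step 13.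

**Step 12**
Reactants: 20 2,4,6-trifluorobenzaldehyde
Product: 21 2,4-bis(benzyloxy)-6-fluorobenzaldehyde
Conditions: BnOH (2.05 equiv), NaH (2.1 equiv), THF, 0 °C → rt
Reagents that add atoms: benzyl alcohol, OCc1ccccc1
Why: Two SNAr displacements activated by the formyl group (para fluorine first, then one ortho fluorine); the third fluorine, deactivated by the two alkoxy groups, should remain.

**Step 13**
Reactants: 19 (furochromenone of step 11); 21 2,4-bis(benzyloxy)-6-fluorobenzaldehyde
Product: 22 2,4-bis(benzyloxy)-6-{[(2S)-5-(benzyloxy)-2,8-bis[4-(benzyloxy)phenyl]-6-bromo-3,4-dihydro-2H-furo[2,3-h]chromen-9-yl]oxy}benzaldehyde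
Conditions: Cs2CO3 (1.5 equiv), DMF, 90 °C
Reagents that add atoms: none
Why: SNAr O-arylation: the ambident enolate of 19 reacts at oxygen, which gives the aromatic benzofuran, and displaces the fluoride ortho to the formyl group.

**Step 14**
Reactants: 22 (3-aryloxy-2-arylbenzofuran aldehyde of step 13)
Product: 23 (2S,2′S,8′S)-4,5′,6-tris(benzyloxy)-2′,8′-bis[4-(benzyloxy)phenyl]-6′-bromo-3′,4′-dihydro-2′H,3H,8′H-spiro[1-benzofuran-2,9′-furo[2,3-h]chromen]-3-one (8′-aryl cis to the benzofuranone ring oxygen)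
Conditions: aminoindanol-derived N-mesityl triazolium tetrafluoroborate (20 mol %), K3PO4 (20 mol %), 1,4-dioxane, 80 °C
Reagents that add atoms: none
Why: Proposed new method: the carbene adds to the aldehyde to give the enaminol (acyl-anion equivalent), whose nucleophilic carbon lies five atoms from C-9 and should add across the furan C-8=C-9 bond in a concerted, asynchronous Conia-ene-like transition state in which the enol O–H proton goes to C-8 while the C–C bond forms at the oxygen-bearing C-9 (5-exo), the positive charge building at C-9 being stabilised by the ether oxygen and the trioxygenated arene; collapse releases the carbene and the benzofuran-3-one, and because H and acyl arrive on the same face the C-8′ hydrogen is cis to the new carbonyl, that is the aryl group is cis to the ring oxygen as in the target, while the chiral triazolylidene chooses the face independently of the remote flavan centre; the closest known reaction type is the carbene-catalysed intramolecular hydroacylation of unactivated alkenes and its dearomatising variant on benzofurans tethered through a CH2O link, which close six-membered ketones with a quaternary centre, whereas here the tether is the enol-ether oxygen itself and a five-membered ring closes onto a tetrasubstituted double bond.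

**Step 15**
Reactants: 23 (penta-O-benzyl-6′-bromodaphnodorin C of step 14)
Product: 24 daphnodorin C, (2S,2′S,8′S)-4,5′,6-trihydroxy-2′,8′-bis(4-hydroxyphenyl)-3′,4′-dihydro-2′H,3H,8′H-spiro[1-benzofuran-2,9′-furo[2,3-h]chromen]-3-one
Conditions: H2 (1 atm), 10 % Pd/C, NaOAc (1.5 equiv), EtOAc–MeOH, rt
Reagents that add atoms: none
Why: Hydrogenolysis removes the five O-benzyl groups and the aryl bromine under buffered neutral conditions, under which the two cyclic benzylic ethers and the vinylogous-ester-like ketone should survive and no stereocentre is touched.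

**Compound list**

1 | phloroglucinol | Oc1cc(O)cc(O)c1 | starting material
2 | 2-[4-(benzyloxy)phenyl]acetonitrile | N#CCc1ccc(OCc2ccccc2)cc1 | starting material
3 | 2-[4-(benzyloxy)phenyl]-1-(2,4,6-trihydroxyphenyl)ethan-1-iminium chloride | [NH2+]=C(Cc1ccc(OCc2ccccc2)cc1)c1c(O)cc(O)cc1O.[Cl-] | intermediate (not isolated)
4 | 2-[4-(benzyloxy)phenyl]-1-(2,4,6-trihydroxyphenyl)ethan-1-one | O=C(Cc1ccc(OCc2ccccc2)cc1)c1c(O)cc(O)cc1O | intermediate
5 | 1-[4-(benzyloxy)-2,6-dihydroxyphenyl]-2-[4-(benzyloxy)phenyl]ethan-1-one | O=C(Cc1ccc(OCc2ccccc2)cc1)c1c(O)cc(OCc2ccccc2)cc1O | intermediate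
6 | 4-(benzyloxy)benzaldehyde | O=Cc1ccc(OCc2ccccc2)cc1 | starting material
7 | ethyl (2E)-3-[4-(benzyloxy)phenyl]prop-2-enoate | CCOC(=O)/C=C/c1ccc(OCc2ccccc2)cc1 | intermediate
8 | (2E)-3-[4-(benzyloxy)phenyl]prop-2-en-1-ol | OC/C=C/c1ccc(OCc2ccccc2)cc1 | intermediate
9 | (2E)-3-[4-(benzyloxy)phenyl]prop-2-en-1-yl methyl carbonate | COC(=O)OC/C=C/c1ccc(OCc2ccccc2)cc1 | intermediate
10 | 1-[4-(benzyloxy)-2-{[(1S)-1-[4-(benzyloxy)phenyl]prop-2-en-1-yl]oxy}-6-hydroxyphenyl]-2-[4-(benzyloxy)phenyl]ethan-1-one | O=C(Cc1ccc(OCc2ccccc2)cc1)c1c(O)cc(OCc2ccccc2)cc1O[C@@H](C=C)c1ccc(OCc2ccccc2)cc1 | intermediate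
11 | 1-[4-(benzyloxy)-3-bromo-2-hydroxy-6-{[(1S)-1-[4-(benzyloxy)phenyl]prop-2-en-1-yl]oxy}phenyl]-2-[4-(benzyloxy)phenyl]ethan-1-one | O=C(Cc1ccc(OCc2ccccc2)cc1)c1c(O)c(Br)c(OCc2ccccc2)cc1O[C@@H](C=C)c1ccc(OCc2ccccc2)cc1 | intermediate (not isolated)
12 | 1-[4-(benzyloxy)-3-bromo-2-hydroxy-5-iodo-6-{[(1S)-1-[4-(benzyloxy)phenyl]prop-2-en-1-yl]oxy}phenyl]-2-[4-(benzyloxy)phenyl]ethan-1-one | O=C(Cc1ccc(OCc2ccccc2)cc1)c1c(O)c(Br)c(OCc2ccccc2)c(I)c1O[C@@H](C=C)c1ccc(OCc2ccccc2)cc1 | intermediate
13 | 1-[(2S,3RS)-4-(benzyloxy)-2-[4-(benzyloxy)phenyl]-5-bromo-3-(hydroperoxymethyl)-6-hydroxy-2,3-dihydro-1-benzofuran-7-yl]-2-[4-(benzyloxy)phenyl]ethan-1-one | O=C(Cc1ccc(OCc2ccccc2)cc1)c1c(O)c(Br)c(OCc2ccccc2)c2c1O[C@H](c1ccc(OCc3ccccc3)cc1)C2COO | intermediate (not isolated)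
14 | 1-[(2S,3RS)-4-(benzyloxy)-2-[4-(benzyloxy)phenyl]-5-bromo-6-hydroxy-3-(hydroxymethyl)-2,3-dihydro-1-benzofuran-7-yl]-2-[4-(benzyloxy)phenyl]ethan-1-one | O=C(Cc1ccc(OCc2ccccc2)cc1)c1c(O)c(Br)c(OCc2ccccc2)c2c1O[C@H](c1ccc(OCc3ccccc3)cc1)C2CO | intermediate
15 | 1-[(2S,3RS)-4-(benzyloxy)-2-[4-(benzyloxy)phenyl]-5-bromo-6-hydroxy-3-(iodomethyl)-2,3-dihydro-1-benzofuran-7-yl]-2-[4-(benzyloxy)phenyl]ethan-1-one | O=C(Cc1ccc(OCc2ccccc2)cc1)c1c(O)c(Br)c(OCc2ccccc2)c2c1O[C@H](c1ccc(OCc3ccccc3)cc1)C2CI | intermediate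
16 | 1-[(2R,3RS)-5-(benzyloxy)-2-[4-(benzyloxy)phenyl]-6-bromo-7-hydroxy-3-iodo-3,4-dihydro-2H-chromen-8-yl]-2-[4-(benzyloxy)phenyl]ethan-1-one | O=C(Cc1ccc(OCc2ccccc2)cc1)c1c(O)c(Br)c(OCc2ccccc2)c2c1O[C@H](c1ccc(OCc3ccccc3)cc1)C(I)C2 | intermediate (not isolated)
17 | 1-[(2S)-5-(benzyloxy)-2-[4-(benzyloxy)phenyl]-6-bromo-7-hydroxy-3,4-dihydro-2H-chromen-8-yl]-2-[4-(benzyloxy)phenyl]ethan-1-one | O=C(Cc1ccc(OCc2ccccc2)cc1)c1c(O)c(Br)c(OCc2ccccc2)c2c1O[C@H](c1ccc(OCc3ccccc3)cc1)CC2 | intermediate
18 | 1-[(2S)-5-(benzyloxy)-2-[4-(benzyloxy)phenyl]-6-bromo-7-hydroxy-3,4-dihydro-2H-chromen-8-yl]-2-[4-(benzyloxy)phenyl]-2-iodoethan-1-one | O=C(C(I)c1ccc(OCc2ccccc2)cc1)c1c(O)c(Br)c(OCc2ccccc2)c2c1O[C@H](c1ccc(OCc3ccccc3)cc1)CC2 | intermediate (not isolated)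
19 | (2S,8RS)-5-(benzyloxy)-2,8-bis[4-(benzyloxy)phenyl]-6-bromo-2,3,4,8-tetrahydro-9H-furo[2,3-h]chromen-9-one | O=C1C(c2ccc(OCc3ccccc3)cc2)Oc2c(Br)c(OCc3ccccc3)c3CC[C@@H](c4ccc(OCc5ccccc5)cc4)Oc3c12 | intermediate
20 | 2,4,6-trifluorobenzaldehyde | O=Cc1c(F)cc(F)cc1F | starting material
21 | 2,4-bis(benzyloxy)-6-fluorobenzaldehyde | O=Cc1c(F)cc(OCc2ccccc2)cc1OCc1ccccc1 | intermediate
22 | 2,4-bis(benzyloxy)-6-{[(2S)-5-(benzyloxy)-2,8-bis[4-(benzyloxy)phenyl]-6-bromo-3,4-dihydro-2H-furo[2,3-h]chromen-9-yl]oxy}benzaldehyde | O=Cc1c(Oc2c(-c3ccc(OCc4ccccc4)cc3)oc3c(Br)c(OCc4ccccc4)c4CC[C@@H](c5ccc(OCc6ccccc6)cc5)Oc4c23)cc(OCc2ccccc2)cc1OCc1ccccc1 | intermediate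
23 | (2S,2′S,8′S)-4,5′,6-tris(benzyloxy)-2′,8′-bis[4-(benzyloxy)phenyl]-6′-bromo-3′,4′-dihydro-2′H,3H,8′H-spiro[1-benzofuran-2,9′-furo[2,3-h]chromen]-3-one | O=C1c2c(OCc3ccccc3)cc(OCc3ccccc3)cc2O[C@]12c1c(c(Br)c(OCc3ccccc3)c3c1O[C@H](c1ccc(OCc4ccccc4)cc1)CC3)O[C@H]2c1ccc(OCc3ccccc3)cc1 | intermediate
24 | daphnodorin C, (2S,2′S,8′S)-4,5′,6-trihydroxy-2′,8′-bis(4-hydroxyphenyl)-3′,4′-dihydro-2′H,3H,8′H-spiro[1-benzofuran-2,9′-furo[2,3-h]chromen]-3-one | O=C1c2c(O)cc(O)cc2O[C@]12c1c(cc(O)c3c1O[C@H](c1ccc(O)cc1)CC3)O[C@H]2c1ccc(O)cc1 | target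

**Count and risks**

Total step count: 15. Longest linear sequence: 12 (steps 3–11 and 13–15, from 6).

Steps most likely to fail:

1. Step 14. The carbene-bound acyl-anion equivalent may fail to add to the hindered, electron-rich tetrasubstituted double bond, may add at C-8 (6-endo) instead of C-9, or may add with poor facial selectivity. The fallback sets out from 22 and comes back at 23. Pinnick oxidation (NaClO2, NaH2PO4, 2-methyl-2-butene) would give the carboxylic acid 2,4-bis(benzyloxy)-6-{[(2S)-5-(benzyloxy)-2,8-bis[4-(benzyloxy)phenyl]-6-bromo-3,4-dihydro-2H-furo[2,3-h]chromen-9-yl]oxy}benzoic acid F1. PhSeSePh/PBu3 would turn it into the Se-phenyl selenoester F2. Bu3SnH/AIBN (slow addition, PhH, 80 °C) would then generate the aroyl radical, which should close 5-exo onto C-9 of the benzofuran to the benzylic, oxygen-stabilised C-8 radical that is reduced by the stannane (acyl-radical cyclisation onto a heteroarene). This would give 23 together with its diastereomers, since the spiro centre is then formed without absolute control, and they would be separated by chromatography.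

2. Step 10. The primary radical may be reduced before the slow 1,2-aryl shift, the iodine-transfer chain may stall, or the rearranged β-aryloxy radical may fragment with ring opening. The fallback sets out from 12 and comes back at 17, bypassing steps 8–10. Hydroboration of the vinyl group with 9-BBN (excess, THF) would give the primary alkylborane F3. Intramolecular B-alkyl Suzuki–Miyaura coupling at the C–I bond in the same pot (Pd(dppf)Cl2, aqueous K3PO4, DMF, 60 °C; the C–Br bond is left) would close the chroman C-4–C-4a bond directly.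

3. Step 6. The chelated, acyl-stabilised phenoxide may be too weak a nucleophile, C-allylation or linear ether may form, and the product may lose ee by re-ionisation. The fallback sets out from 5 and comes back at 10. Mitsunobu etherification (PPh3, DIAD, toluene, 0 °C) of 5 with (1R)-3-chloro-1-[4-(benzyloxy)phenyl]propan-1-ol F4 (from CBS reduction of the corresponding 3-chloropropiophenone) should proceed with inversion to the (S)-3-chloropropyl ether F5. E2 elimination of HCl (KOt-Bu, 3 equiv, THF, 0 °C) would then give 10.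

**Further compounds**

F1 | step 14 | 2,4-bis(benzyloxy)-6-{[(2S)-5-(benzyloxy)-2,8-bis[4-(benzyloxy)phenyl]-6-bromo-3,4-dihydro-2H-furo[2,3-h]chromen-9-yl]oxy}benzoic acid | OC(=O)c1c(Oc2c(-c3ccc(OCc4ccccc4)cc3)oc3c(Br)c(OCc4ccccc4)c4CC[C@@H](c5ccc(OCc6ccccc6)cc5)Oc4c23)cc(OCc2ccccc2)cc1OCc1ccccc1
F2 | step 14 | Se-phenyl 2,4-bis(benzyloxy)-6-{[(2S)-5-(benzyloxy)-2,8-bis[4-(benzyloxy)phenyl]-6-bromo-3,4-dihydro-2H-furo[2,3-h]chromen-9-yl]oxy}benzenecarboselenoate | O=C([Se]c1ccccc1)c1c(Oc2c(-c3ccc(OCc4ccccc4)cc3)oc3c(Br)c(OCc4ccccc4)c4CC[C@@H](c5ccc(OCc6ccccc6)cc5)Oc4c23)cc(OCc2ccccc2)cc1OCc1ccccc1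
F3 | step 10 | 1-[4-(benzyloxy)-3-bromo-2-hydroxy-5-iodo-6-{[(1S)-1-[4-(benzyloxy)phenyl]-3-(9-borabicyclo[3.3.1]nonan-9-yl)propyl]oxy}phenyl]-2-[4-(benzyloxy)phenyl]ethan-1-one | O=C(Cc1ccc(OCc2ccccc2)cc1)c1c(O)c(Br)c(OCc2ccccc2)c(I)c1O[C@@H](CCB1C2CCCC1CCC2)c1ccc(OCc2ccccc2)cc1
F4 | step 6 | (1R)-3-chloro-1-[4-(benzyloxy)phenyl]propan-1-ol | O[C@H](CCCl)c1ccc(OCc2ccccc2)cc1
F5 | step 6 | 1-[4-(benzyloxy)-2-{[(1S)-1-[4-(benzyloxy)phenyl]-3-chloropropyl]oxy}-6-hydroxyphenyl]-2-[4-(benzyloxy)phenyl]ethan-1-one | O=C(Cc1ccc(OCc2ccccc2)cc1)c1c(O)cc(OCc2ccccc2)cc1O[C@@H](CCCl)c1ccc(OCc2ccccc2)cc1
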